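**Plan**
Retrosynthesis: the three benzyl ethers come off first. Then O1–C2 and C4–C4a of the pyranone are cut together, then the C8–CH2 bond of the bridge, then the formyl, O-methyl and acyl bonds of the dihydrochalcone ring, back to 2-methylphloroglucinol.
Enabling feature: the pyranone ring (O1, C2, C3, C4) is fused through C4a/C8a to a phloroglucinol ring that carries the bridge at C8. Without the pyranone and with O5 benzylated, this ring has a mirror plane through C8 and C5. C4a/C6 and O1/O7 are then equivalent pairs, so only the 8-substituted flavone can form.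
Forward: the hexasubstituted ring A′ is finished first (acylation, 4′-O-methylation, formylation, benzylation). Its aldehyde is joined to the aryllithium generated between the two MOM ethers of protected phloroglucinol, the carbinol is deoxygenated and the MOM groups are removed.
The 3-methoxy-2-phenylpyranone is the only ring made in the route. It arises by acid-free thermal annulation with methyl 2-methoxybenzoylacetate, and hydrogenolysis ends the route.
Stereochemistry: the target has no stereocentre. The centres met on the way (carbinol carbon, C2 of the ketoester) are racemic and are erased.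

Key step: step 11

Remark: the target contains no stereocentre and no configurationally stable axis. It is therefore one achiral compound, and no enantioselective step is needed.

**Step 1**
Reactants: 1 2-methylphloroglucinol; 2 hydrocinnamoyl chloride
Product: 3 1-(2,4,6-trihydroxy-3-methylphenyl)-3-phenylpropan-1-one
Conditions: AlCl3 (4 equiv), CH2Cl2–MeNO2, 0 → 45 °C; then ice/1 M HCl
Reagents that add atoms: none
Why: Friedel–Crafts acylation of a phloroglucinol, in which the two open ring carbons of 1 are equivalent and the first acyl group deactivates the ring, so a single monoketone is expected (any aryl ester formed first undergoes Fries rearrangement under these conditions).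

**Step 2**
Reactants: 3 1-(2,4,6-trihydroxy-3-methylphenyl)-3-phenylpropan-1-one
Product: 4 1-(2,6-dihydroxy-4-methoxy-3-methylphenyl)-3-phenylpropan-1-one
Conditions: Me2SO4 (1.0 equiv), K2CO3 (1.05 equiv), acetone, rt → 40 °C
Reagents that add atoms: dimethyl sulfate, COS(=O)(=O)OC
Why: Selective Williamson-type O-methylation, since the hydroxyl para to the ketone is the most acidic one, while the two ortho hydroxyls are held back by hydrogen bonding to the acyl group and by its bulk.

**Step 3**
Reactants: 4 1-(2,6-dihydroxy-4-methoxy-3-methylphenyl)-3-phenylpropan-1-one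
Product: 6 2,4-dihydroxy-6-methoxy-5-methyl-3-(3-phenylpropanoyl)benzaldehyde, via α-chlorobenzyl methyl ether 5 (not isolated)
Conditions: Cl2CHOMe (1.5 equiv), TiCl4 (3.5 equiv), CH2Cl2, –10 → 0 °C; then 1 M HCl, rt
Reagents that add atoms: dichloromethyl methyl ether, COC(Cl)Cl; water, O
Why: Rieche formylation, known for acylphloroglucinols, strikes the only unsubstituted ring carbon (ortho to a titanium-bound phenol) and 5 is hydrolysed on work-up; it is preferred to a Vilsmeier reagent, which would attack the α-methylene of a 2′-hydroxydihydrochalcone and lead to a 3-benzylchromone.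

**Step 4**
Reactants: 6 2,4-dihydroxy-6-methoxy-5-methyl-3-(3-phenylpropanoyl)benzaldehyde
Product: 7 2,4-bis(benzyloxy)-6-methoxy-5-methyl-3-(3-phenylpropanoyl)benzaldehyde
Conditions: BnBr (3 equiv), K2CO3 (4 equiv), Bu4NI (cat.), DMF, 60 °C
Reagents that add atoms: benzyl bromide, BrCc1ccccc1
Why: Williamson benzylation in a dipolar aprotic solvent overcomes the chelation of both phenols, and no open ring carbon is left for aromatic C-benzylation.

**Step 5**
Reactants: 8 phloroglucinol (anhydrous)
Product: 9 5-(benzyloxy)benzene-1,3-diol
Conditions: 8 (3 equiv), BnBr (1 equiv), K2CO3 (1.1 equiv), DMF, rt → 50 °C; surplus 8 washed out with water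
Reagents that add atoms: benzyl bromide, BrCc1ccccc1
Why: Statistical Williamson mono-O-benzylation of a C3-symmetric triol, in which the excess of the cheap, water-soluble triol suppresses di- and tribenzylation.

**Step 6**
Reactants: 9 5-(benzyloxy)benzene-1,3-diol
Product: 10 1-(benzyloxy)-3,5-bis(methoxymethoxy)benzene
Conditions: MOMCl (3 equiv), iPr2NEt (4 equiv), CH2Cl2, 0 °C → rt
Reagents that add atoms: chloromethyl methyl ether, COCCl
Why: Standard MOM protection of phenols, which caps both acidic protons and installs the two chelating groups that direct the metalation in the next step.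

**Step 7**
Reactants: 10 1-(benzyloxy)-3,5-bis(methoxymethoxy)benzene; 7 2,4-bis(benzyloxy)-6-methoxy-5-methyl-3-(3-phenylpropanoyl)benzaldehyde
Product: 12 1-[2,6-bis(benzyloxy)-3-{[4-(benzyloxy)-2,6-bis(methoxymethoxy)phenyl](hydroxy)methyl}-4-methoxy-5-methylphenyl]-3-phenylpropan-1-one (racemic), via aryllithium 11 (not isolated)
Conditions: 10 (1.5 equiv), n-BuLi (1.4 equiv), THF, 0 °C, 1 h; then 7, –78 → –40 °C; aq NH4Cl
Reagents that add atoms: n-butyllithium, [Li]CCCC (supplies the lithium of 11 only; no atom of it remains in 12)
Why: Directed ortho-metalation takes place at the carbon flanked by the two chelating OMOM groups, and the aryllithium adds 1,2 to the aldehyde rather than to the ketone, which is twisted between two benzyloxy groups and at worst is enolised and returned on quench; the new carbinol centre is racemic and is removed in step 8.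

**Step 8**
Reactants: 12 diaryl carbinol
Product: 13 1-[2,6-bis(benzyloxy)-3-{[4-(benzyloxy)-2,6-bis(methoxymethoxy)phenyl]methyl}-4-methoxy-5-methylphenyl]-3-phenylpropan-1-one
Conditions: Et3SiH (5 equiv), TFA (3 equiv), CH2Cl2, –30 → 0 °C; aq NaHCO3
Reagents that add atoms: none
Why: In this ionic hydrogenation the carbinol, flanked by six alkoxy groups in ortho and para positions, ionises with little acid at low temperature and the cation is trapped by the silane, long before the ketone or the benzyl ethers react; partial loss of MOM does no harm because step 9 removes both groups.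

**Step 9**
Reactants: 13 bis-MOM diarylmethane
Product: 14 1-[2,6-bis(benzyloxy)-3-{[4-(benzyloxy)-2,6-dihydroxyphenyl]methyl}-4-methoxy-5-methylphenyl]-3-phenylpropan-1-one
Conditions: conc. HCl (cat.), MeOH–THF, 45 °C
Reagents that add atoms: none
Why: Acid-catalysed acetal exchange with methanol is the usual cleavage of phenolic MOM ethers; it carries the formaldehyde unit away as its dimethyl acetal, so it cannot re-attack the electron-rich ring, and it leaves benzyl ethers and the hindered ketone untouched.

**Step 10**
Reactants: 15 methyl methoxyacetate; 16 benzoyl chloride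
Product: 18 methyl 2-methoxy-3-oxo-3-phenylpropanoate (racemic and enolisable), via lithium ester enolate 17 (not isolated)
Conditions: 15 (2.1 equiv), LDA (2.1 equiv), THF, –78 °C; 16 (1.0 equiv), –78 → 0 °C; 1 M HCl
Reagents that add atoms: lithium diisopropylamide, CC(C)N([Li])C(C)C (supplies the lithium of 17 only; no atom of it remains in 18)
Why: Crossed Claisen-type C-acylation of a preformed lithium ester enolate with an acid chloride, in which the second equivalent of enolate deprotonates the more acidic β-ketoester and so protects it from further acylation.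

**Step 11**
Reactants: 14 bridged 2-benzyl-5-(benzyloxy)resorcinol; 18 methyl 2-methoxy-3-oxo-3-phenylpropanoate
Product: 21 5-(benzyloxy)-8-{[2,4-bis(benzyloxy)-6-methoxy-5-methyl-3-(3-phenylpropanoyl)phenyl]methyl}-7-hydroxy-3-methoxy-2-phenyl-4H-chromen-4-one, via α-oxoketene 19 (not isolated), via aryl 1,3-diketone 20 (not isolated)
Conditions: 18 (2 equiv, in two portions), minimum Ph2O, 240 °C (oil bath or microwave), N2 sweep to remove MeOH and H2O, no acid or base
Reagents that add atoms: none
Why: On heating, 18 loses methanol to give α-oxoketene 19, which acylates the free resorcinol-type ring of 14 at a carbon lying between a hydroxyl and the benzyloxy group (C4–C4a) to give diketone 20, while any aryl ester formed by O-acylation reverts to phenol and ketene at this temperature. The hydroxyl next to the new acyl group then adds to the benzoyl carbonyl in a 6-exo-trig closure and the hemiketal loses water (O1–C2), so the pyranone ring appears with its 3-methoxy group already in place. The closest known reaction is the Mentzer pyrone synthesis, the catalyst-free thermal condensation of phloroglucinol-type phenols with benzoylacetates or 2-substituted β-ketoesters to give flavones and 2,3-disubstituted chromones. No stereocentre is formed, and the enolisable centre of 18 and 20 ends as sp2 C3. Ring selectivity follows from ring A′ being hexasubstituted with all its oxygens alkylated, and the 8- over the 6-isomer is enforced because the two open carbons of the reacting ring are mirror images and the oxygen para to the bridge is benzylated, so only a hydroxyl adjacent to the bridge can close. The absence of acid disfavours the Pechmann (coumarin) pathway, and the new C4 carbonyl deactivates the ring against a second annulation at C6/O7.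

**Step 12**
Reactants: 21 tri-O-benzyl flavone
Product: 22 8-{[2,4-dihydroxy-6-methoxy-5-methyl-3-(3-phenylpropanoyl)phenyl]methyl}-5,7-dihydroxy-3-methoxy-2-phenyl-4H-chromen-4-one (target)
Conditions: H2 (1 atm), 10% Pd/C, EtOAc–MeOH, rt
Reagents that add atoms: none
Why: Catalytic hydrogenolysis cleaves the three aryl benzyl ethers under conditions that should leave intact the tetrasubstituted C2=C3 bond of a 3-methoxyflavone, the chelated aryl ketone, the methyl ethers and the diarylmethane.

**Compound list**
1 | 2-methylphloroglucinol | Cc1c(O)cc(O)cc1O | starting material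
2 | hydrocinnamoyl chloride | O=C(Cl)CCc1ccccc1 | starting material
3 | 1-(2,4,6-trihydroxy-3-methylphenyl)-3-phenylpropan-1-one | Cc1c(O)cc(O)c(C(=O)CCc2ccccc2)c1O | intermediate
4 | 1-(2,6-dihydroxy-4-methoxy-3-methylphenyl)-3-phenylpropan-1-one | COc1cc(O)c(C(=O)CCc2ccccc2)c(O)c1C | intermediate
5 | 1-{3-[chloro(methoxy)methyl]-2,6-dihydroxy-4-methoxy-5-methylphenyl}-3-phenylpropan-1-one (formed in situ, racemic) | COc1c(C)c(O)c(C(=O)CCc2ccccc2)c(O)c1C(Cl)OC | intermediate
6 | 2,4-dihydroxy-6-methoxy-5-methyl-3-(3-phenylpropanoyl)benzaldehyde | COc1c(C)c(O)c(C(=O)CCc2ccccc2)c(O)c1C=O | intermediate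
7 | 2,4-bis(benzyloxy)-6-methoxy-5-methyl-3-(3-phenylpropanoyl)benzaldehyde | COc1c(C)c(OCc2ccccc2)c(C(=O)CCc2ccccc2)c(OCc2ccccc2)c1C=O | intermediate
8 | phloroglucinol | Oc1cc(O)cc(O)c1 | starting material
9 | 5-(benzyloxy)benzene-1,3-diol | Oc1cc(O)cc(OCc2ccccc2)c1 | intermediate
10 | 1-(benzyloxy)-3,5-bis(methoxymethoxy)benzene | COCOc1cc(OCc2ccccc2)cc(OCOC)c1 | intermediate
11 | [4-(benzyloxy)-2,6-bis(methoxymethoxy)phenyl]lithium (formed in situ) | [Li]c1c(OCOC)cc(OCc2ccccc2)cc1OCOC | intermediate
12 | 1-[2,6-bis(benzyloxy)-3-{[4-(benzyloxy)-2,6-bis(methoxymethoxy)phenyl](hydroxy)methyl}-4-methoxy-5-methylphenyl]-3-phenylpropan-1-one (racemic) | COc1c(C)c(OCc2ccccc2)c(C(=O)CCc2ccccc2)c(OCc2ccccc2)c1C(O)c1c(OCOC)cc(OCc2ccccc2)cc1OCOC | intermediate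
13 | 1-[2,6-bis(benzyloxy)-3-{[4-(benzyloxy)-2,6-bis(methoxymethoxy)phenyl]methyl}-4-methoxy-5-methylphenyl]-3-phenylpropan-1-one | COc1c(C)c(OCc2ccccc2)c(C(=O)CCc2ccccc2)c(OCc2ccccc2)c1Cc1c(OCOC)cc(OCc2ccccc2)cc1OCOC | intermediate
14 | 1-[2,6-bis(benzyloxy)-3-{[4-(benzyloxy)-2,6-dihydroxyphenyl]methyl}-4-methoxy-5-methylphenyl]-3-phenylpropan-1-one | COc1c(C)c(OCc2ccccc2)c(C(=O)CCc2ccccc2)c(OCc2ccccc2)c1Cc1c(O)cc(OCc2ccccc2)cc1O | intermediate
15 | methyl methoxyacetate | COCC(=O)OC | starting material
16 | benzoyl chloride | O=C(Cl)c1ccccc1 | starting material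
17 | lithium enolate of methyl methoxyacetate (formed in situ, geometry not defined) | COC=C(O[Li])OC | intermediate
18 | methyl 2-methoxy-3-oxo-3-phenylpropanoate (racemic, enolisable) | COC(=O)C(OC)C(=O)c1ccccc1 | intermediate
19 | 2-methoxy-3-oxo-3-phenylprop-1-en-1-one, the α-oxoketene (formed in situ) | COC(=C=O)C(=O)c1ccccc1 | intermediate
20 | 1-[6-(benzyloxy)-3-{[2,4-bis(benzyloxy)-6-methoxy-5-methyl-3-(3-phenylpropanoyl)phenyl]methyl}-2,4-dihydroxyphenyl]-2-methoxy-3-phenylpropane-1,3-dione (formed in situ, racemic, enolisable) | COc1c(C)c(OCc2ccccc2)c(C(=O)CCc2ccccc2)c(OCc2ccccc2)c1Cc1c(O)cc(OCc2ccccc2)c(C(=O)C(OC)C(=O)c2ccccc2)c1O | intermediate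
21 | 5-(benzyloxy)-8-{[2,4-bis(benzyloxy)-6-methoxy-5-methyl-3-(3-phenylpropanoyl)phenyl]methyl}-7-hydroxy-3-methoxy-2-phenyl-4H-chromen-4-one | COc1c(C)c(OCc2ccccc2)c(C(=O)CCc2ccccc2)c(OCc2ccccc2)c1Cc1c(O)cc(OCc2ccccc2)c2c(=O)c(OC)c(-c3ccccc3)oc12 | intermediate
22 | 8-{[2,4-dihydroxy-6-methoxy-5-methyl-3-(3-phenylpropanoyl)phenyl]methyl}-5,7-dihydroxy-3-methoxy-2-phenyl-4H-chromen-4-one | COc1c(C)c(O)c(C(=O)CCc2ccccc2)c(O)c1Cc1c(O)cc(O)c2c(=O)c(OC)c(-c3ccccc3)oc12 | target

**Total step count:** 12.
**Longest linear sequence:** 9 steps (1, 2, 3, 4, 7, 8, 9, 11, 12).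

**Steps most likely to fail**

Step 11. The long exposure to about 240 °C may cause loss or migration of benzyl groups. Self-condensation of the ketene may outrun C-acylation of the flanked ring carbon. Part of the material may also follow the coumarin-forming pathway. The fallback sets out from 14 and comes back at 21, and it makes the two bonds one after the other.
- Houben–Hoesch acylation of 14 with methoxyacetonitrile (ZnCl2, dry HCl, Et2O, 0 °C; then warm water) should place a methoxyacetyl group on one of the two equivalent ring carbons. This gives the ω-methoxyacetophenone F1.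
- Allan–Robinson condensation of F1 with benzoic anhydride and sodium benzoate (about 170 °C) should close the pyranone through the only ortho hydroxyl and acylate the remaining phenol. This gives the flavone 7-O-benzoate F2.
- Brief treatment of F2 with aqueous KOH in EtOH, followed by acidification, frees the 7-hydroxyl and gives 21.

Step 7. Proton transfer from the α-methylene of the ketone may quench the aryllithium. Addition between two doubly ortho-substituted partners may be slow. Some metalation may occur next to the benzyloxy group. The fallback sets out from 7 and from aryllithium 11 and comes back at 13, so step 8 is bypassed as well. It replaces the carbonyl addition by an sp3–sp2 cross-coupling.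
- NaBH4 (MeOH–THF, –20 °C) should reduce only the aldehyde of 7 to the benzylic alcohol F3.
- An Appel reaction (CBr4, PPh3, CH2Cl2, 0 °C) converts F3 into the benzylic bromide F4, which is used crude.
- Aryllithium 11 is transmetalated with ZnCl2 to the arylzinc chloride F5, which tolerates the ketone.
- Negishi coupling of F4 with F5 (Pd2(dba)3, SPhos, THF, 50 °C) should give 13 directly.

Step 2. Discrimination between the para hydroxyl and the ortho hydroxyls may be incomplete, which leads to over-methylation or methylation at the wrong oxygen. The fallback sets out from 3 and comes back at 4. It moves the selectivity from the alkylation to a dealkylation.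
- Exhaustive methylation (excess Me2SO4, K2CO3, acetone, reflux) gives the trimethyl ether F6.
- AlCl3 (PhCl, 80–100 °C) then removes only the two methyl groups ortho to the ketone through chelation. The 4′-methyl ether stays in place, and 4 results.

**Further compounds**
F1 | step 11 | 1-[2,6-bis(benzyloxy)-3-{[4-(benzyloxy)-2,6-dihydroxy-3-(methoxyacetyl)phenyl]methyl}-4-methoxy-5-methylphenyl]-3-phenylpropan-1-one | COc1c(C)c(OCc2ccccc2)c(C(=O)CCc2ccccc2)c(OCc2ccccc2)c1Cc1c(O)cc(OCc2ccccc2)c(C(=O)COC)c1O
F2 | step 11 | 5-(benzyloxy)-8-{[2,4-bis(benzyloxy)-6-methoxy-5-methyl-3-(3-phenylpropanoyl)phenyl]methyl}-3-methoxy-4-oxo-2-phenyl-4H-chromen-7-yl benzoate | COc1c(C)c(OCc2ccccc2)c(C(=O)CCc2ccccc2)c(OCc2ccccc2)c1Cc1c(OC(=O)c2ccccc2)cc(OCc2ccccc2)c2c(=O)c(OC)c(-c3ccccc3)oc12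
F3 | step 7 | 1-[2,6-bis(benzyloxy)-3-(hydroxymethyl)-4-methoxy-5-methylphenyl]-3-phenylpropan-1-one | COc1c(C)c(OCc2ccccc2)c(C(=O)CCc2ccccc2)c(OCc2ccccc2)c1CO
F4 | step 7 | 1-[2,6-bis(benzyloxy)-3-(bromomethyl)-4-methoxy-5-methylphenyl]-3-phenylpropan-1-one | COc1c(C)c(OCc2ccccc2)c(C(=O)CCc2ccccc2)c(OCc2ccccc2)c1CBr
F5 | step 7 | [4-(benzyloxy)-2,6-bis(methoxymethoxy)phenyl]zinc chloride | Cl[Zn]c1c(OCOC)cc(OCc2ccccc2)cc1OCOC
F6 | step 2 | 3-phenyl-1-(2,4,6-trimethoxy-3-methylphenyl)propan-1-one | COc1cc(OC)c(C(=O)CCc2ccccc2)c(OC)c1C
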